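Substrate was left over: in the dawn run 60.3% of the charge still stood at the last reading, in the winter run 88.9%, and both readings were flat from 2.00 min. So I asked what had stopped these flasks while substrate remained.

the same everywhere: free catalyst 12 µM
- noon: substrate 2.1 mM; reagent 2.4 mM; run made earlier
- dawn: substrate 6.1 mM; reagent 2.4 mM; run made earlier
- winter: substrate 21 mM; reagent 2.4 mM; run made earlier
- birch: substrate 2.0 mM; reagent 2.40 mM; time 4.0 min
- cedar: substrate 6.0 mM; reagent 2.40 mM; time 4.0 min
- elm: substrate 20 mM; reagent 2.40 mM; time 4.0 min

| run | time / min | product / % | substrate / % |
|---|---|---|---|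
| noon | 0.333 | 44.1 | 55.3 |
| noon | 0.667 | 74.3 | 25.6 |
| noon | 1.00 | 90.1 | 9.9 |
| noon | 2.00 | 100.0 | 0.2 |
| noon | 4.00 | 99.9 | 0 |
| dawn | 0.333 | 19.4 | 79.8 |
| dawn | 0.667 | 33.4 | 66.1 |
| dawn | 1.00 | 39.3 | 61.1 |
| dawn | 2.00 | 39.8 | 60.7 |
| dawn | 4.00 | 38.5 | 60.3 |
| winter | 0.333 | 6.5 | 94.1 |
| winter | 1.00 | 11.4 | 88.8 |
| winter | 2.00 | 11.6 | 88.4 |
| winter | 3.00 | 11.5 | 88.1 |
| winter | 4.00 | 11.6 | 88.9 |

(readings scatter by 0.3 percentage points)

- candidate steps: catalyst intermediate B <-> by-product + catalyst intermediate C; catalyst intermediate C -> free catalyst + product; reagent + free catalyst <-> catalyst intermediate A; substrate + catalyst intermediate A <-> catalyst intermediate B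
- "hardly changes" means that all values lie within two and a half points (for a concentration: within two and a half percent of the largest)

1. amount of product at the end, in percent of the substrate charged for birch, cedar, elm, in this order
2. the course of these numbers from the first flask to the last (falls all the way / hardly changes / falls, then rises / rises all the way / rises, then falls)

My first question was whether the two stops shared a measure. I multiplied each plateau product fraction by the substrate charge over the reagent charge, which gives product per reagent charged. The readings came to 1.01 for dawn and 1.01 for winter, so one reagent went per product, and reagent was the limiting reagent in those runs.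

That raised the second question: how far does a given charge reach? Elm has 12.0% as its cover, the reagent charge over the substrate charge, capped at the whole substrate charge. Equal charges, a ratio of 1, divide this scale, with reagent left over above that mark and substrate left over below it. Noon stood on the reagent side at 1.14 and reached 100.0%. Birch stands there too, at 1.20, so its cover is 100%, while cedar's is 40.0%. Cedar's cover is lower than birch's, and elm's is lower than cedar's.

The third question was whether the flasks reach their covers in time. Each earlier run was flat by 2.00 min, and the asked time is twice that, so I took the covers as the answer.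

The forecast gave the same: 100%, 40%, 12%, falls all the way, holding that “the plateau is stoichiometric, not an equilibrium or catalyst death”.

The flasks gave 100%, 40.0%, 12.0%: falls all the way.

    catalyst intermediate B ⇌ by-product + catalyst intermediate C (K = 0.0960 M, k = 7.80 s⁻¹)
    catalyst intermediate C → free catalyst + product (k = 240 s⁻¹)
    reagent + free catalyst ⇌ catalyst intermediate A (K = 4300 L mol⁻¹, k = 13000 L mol⁻¹ s⁻¹)
    substrate + catalyst intermediate A ⇌ catalyst intermediate B (K = 32000 L mol⁻¹, k = 8600 L mol⁻¹ s⁻¹)

Cedar, with a cover of 40.0%, ended at 40.0% with 60.0% of its substrate left. Elm ended at its cover of 12.0% with 88.0% of its substrate left, because its reagent was used up, down to 0% of its charge. The same elm run with the using up of reagent taken away reached 80.8% instead of 12.0%, a difference of 69 percentage points.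

(The runs were generated by integration on assumed constants, and the scatter is random.)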